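The leftover is what I reckon with: not the product made, but the gap still open below the level on which a run stops.

| flask | starting material | reagent | protic impurity | temperature | remark | time |
|---|---|---|---|---|---|---|
| spring | 0.20 M | 0.16 M | 0.010 M | 60 °C | run made earlier |  |
| dusk | 0.20 M | 0.16 M | 0.015 M | 102 °C | run made earlier |  |
| elm | 0.20 M | 0.160 M | 0.0200 M | 90 °C |  | 5.0 h |
| alder | 0.20 M | 0.160 M | 0.0200 M | 140 °C |  | 5.0 h |
| maple | 0.20 M | 0.160 M | 0.0200 M | 115 °C |  | 5.0 h |
| cedar | 0.20 M | 0.160 M | 0.0200 M | 65 °C |  | 5.0 h |

| run | time / h | product / % |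
|---|---|---|
| spring | 2.00 | 3 |
| spring | 4.00 | 5 |
| spring | 6.00 | 5 |
| spring | 12.0 | 13 |
| spring | 25.0 | 18 |
| dusk | 0.667 | 34 |
| dusk | 1.33 | 32 |
| dusk | 2.00 | 29 |
| dusk | 3.00 | 31 |

(standard deviation of a reading: 2 percentage points)

* the flask with the highest amount of product, in percent of the starting material charged ("all alike" if they lie within 1.5 percentage points) (elm / alder / maple / cedar / all alike)
* final product, as a percentage of the starting material charged, in elm
* final product, as a percentage of the starting material charged, in alder
* final product, as a percentage of the starting material charged, in maple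
* final product, as a percentage of the starting material charged, in cedar

The dusk run reads flat from 0.667 h to 3.00 h, so I take the mean of its readings, 31.5%, as the ceiling, and I assume the same ceiling for the spring run. At the last spring reading, 18% after 25.0 h, the leftover is a fraction 0.429 of the ceiling. Treating the gap as a first-order relaxation, the spring run has 20.5 h as its gap time, the hours in which the leftover falls to half of itself.

The bench rule says that, with the charge held, a rate rises by a factor of 2 every 10.0 K, so I divide the gap time by that factor. Cedar gets 14.5 h, so 5.0 h leaves a fraction 0.787 and gives 6.71% product. Elm gets 2.56 h, which leaves 0.258 and gives 23.4%.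

The border shows in the dusk run. The rule gives it a gap time of 1.11 h, and the first reading comes at a ratio of 0.601 of that, which leaves 0.660 and means 10.7% product. The reading is 34%, a factor 3.17 above the rule. So, reckoned from the spring run, the rule comes out too slow for the dusk run at 102 °C and 0.015 M protic impurity, and I take my elm figure as a low estimate, with the ceiling above it. Maple and alder, with gap times of 0.452 h and 0.0799 h, come out level at the ceiling on this reckoning, which keeps the ceiling unchanged by assumption.

The forecast names elm, with 35% there, 24% in alder, 29% in maple and 7% in cedar: “This favours elm, though the ceiling's temperature trend is uncertain.” My reckoning stands close to it on cedar, gives 23.4% against its 35% on elm, and parts from it on alder, which I keep level with maple, where the forecast lets the ceiling fall.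

    intermediate A ⇌ intermediate C (K = 0.380, k = 0.00120 s⁻¹, Ea = 93.0 kJ mol⁻¹, ΔH = −4.00 kJ mol⁻¹)
    intermediate C ⇌ starting material (k = 6.30 × 10⁻⁴ s⁻¹, Ea = 120 kJ mol⁻¹)
    starting material ⇌ intermediate A (K = 2.20, k = 0.00880 s⁻¹, Ea = 103 kJ mol⁻¹, ΔH = −45.0 kJ mol⁻¹)
    intermediate C ⇌ product (K = 3.00, k = 9.90 × 10⁻⁴ s⁻¹, Ea = 119 kJ mol⁻¹, ΔH = 39.0 kJ mol⁻¹)
    starting material ⇌ intermediate B (K = 0.330, k = 0.00150 s⁻¹, Ea = 109 kJ mol⁻¹, ΔH = −64.0 kJ mol⁻¹)
    reagent + intermediate B ⇌ intermediate D (K = 160 L mol⁻¹, k = 0.00410 L mol⁻¹ s⁻¹, Ea = 57.0 kJ mol⁻¹, ΔH = 4.00 kJ mol⁻¹)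
    starting material + protic impurity → quenched substrate (k = 0.0340 L mol⁻¹ s⁻¹, Ea = 51.0 kJ mol⁻¹)
    (constants at 90 °C)

The flask with most product is alder, with 39.7%, then maple 31.9%, elm 24.1% and cedar 10.7%. Alder holds 39.7% after 50.0 h as well, a level above the mean of the dusk readings, 31.5%. With its gap time of 0.0799 h, the 5.0 h in alder is 62.6 gap times. In the cedar flask left until 2.0 h, the gap time 14.5 h leaves a fraction 0.909, which means 2.87% product, and that flask holds 4.65%.

The readings come from a simulation for substances that don't exist, noise included.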